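**Retrosynthetic overview**
1. Chebulic acid 29 ⇐ hexabenzyl compound 28 (hydrogenolysis) ⇐ hydroxy aryl triflate 27 by Pd-catalysed carbonylative lactonisation; the isochromanone ring is formed last and its C1 comes from CO.
2. 27 ⇐ dihydrocoumarin 24 (benzyl alcoholysis, triflation of the freed phenol); the side-chain stereocentre comes from trans-selective enolate alkylation of dihydrocoumarin 21 with benzyl bromoacetate.
3. 21 ⇐ δ-lactone 15; the C3–O stereocentre comes from trans-selective enolate hydroxylation of 4-aryl-δ-valerolactone 12.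
4. 12 ⇐ key step: organocatalytic intermolecular Michael addition of dimethyl malonate 8 to enal 7 (sets the benzylic centre C4), then reduction and decarboxylative lactonisation.
5. 7 ⇐ 3,4,5-tris(benzyloxy)benzaldehyde 1 (Dakin, ortho-formylation, O-allylation, Wittig). Ring order: δ-lactone → dihydrocoumarin → isochromanone.

Assumption: 3,4,5-tris(benzyloxy)benzaldehyde (1) is bought as a catalogue compound (otherwise one step from 3,4,5-trihydroxybenzaldehyde with BnBr, K2CO3).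

Step 1
Reactants: 1 3,4,5-tris(benzyloxy)benzaldehyde
Product: 3 3,4,5-tris(benzyloxy)phenol, via aryl formate 2 (not isolated)
Conditions: mCPBA, CH2Cl2, rt; then K2CO3 (cat.), MeOH, rt
Reagents that add atoms: 3-chloroperoxybenzoic acid, O=C(OO)c1cccc(Cl)c1
Why: Dakin-type Baeyer–Villiger oxidation, in which the electron-rich aryl group migrates and the formate is then methanolysed.

Step 2
Reactants: 3 3,4,5-tris(benzyloxy)phenol
Product: 4 2,3,4-tris(benzyloxy)-6-hydroxybenzaldehyde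
Conditions: MgCl2, Et3N, (CH2O)n, MeCN, reflux
Reagents that add atoms: formaldehyde (from paraformaldehyde), C=O
Why: Magnesium-phenoxide-directed ortho-formylation (Casnati–Skattebøl); the two ortho positions are equivalent, so only one product can form.

Step 3
Reactants: 4 2,3,4-tris(benzyloxy)-6-hydroxybenzaldehyde
Product: 5 6-(allyloxy)-2,3,4-tris(benzyloxy)benzaldehyde
Conditions: allyl bromide, K2CO3, DMF, 50 °C
Reagents that add atoms: allyl bromide, C=CCBr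
Why: Williamson etherification gives a phenol protecting group that is orthogonal to the benzyl ethers and is removed later with Pd(0).

Step 4
Reactants: 5 6-(allyloxy)-2,3,4-tris(benzyloxy)benzaldehyde; 6 (triphenylphosphoranylidene)acetaldehyde
Product: 7 (E)-3-[6-(allyloxy)-2,3,4-tris(benzyloxy)phenyl]prop-2-enal
Conditions: toluene, 95 °C
Reagents that add atoms: none
Why: Wittig olefination with the stabilised formylmethylene ylide gives the E-enal.

Step 5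
Reactants: 7 (E)-3-[6-(allyloxy)-2,3,4-tris(benzyloxy)phenyl]prop-2-enal; 8 dimethyl malonate
Product: 9 dimethyl 2-[(1R)-1-[6-(allyloxy)-2,3,4-tris(benzyloxy)phenyl]-3-oxopropyl]propanedioate
Conditions: (S)-α,α-bis[3,5-bis(trifluoromethyl)phenyl]prolinol TMS ether (10 mol%), PhCO2H (10 mol%), EtOH, 0 °C to rt
Reagents that add atoms: none
Why: Iminium-catalysed asymmetric Michael addition (Jørgensen–Hayashi); the silyloxydiarylmethyl group blocks the Re face of the enal β-carbon, so malonate adds to the Si face and gives the (R)-adduct.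

Step 6
Reactants: 9 dimethyl 2-[(1R)-1-[6-(allyloxy)-2,3,4-tris(benzyloxy)phenyl]-3-oxopropyl]propanedioate
Product: 12 (4R)-4-[6-(allyloxy)-2,3,4-tris(benzyloxy)phenyl]oxan-2-one, via hydroxy diester 10 (not isolated), via hydroxy malonic acid 11 (not isolated)
Conditions: NaBH4, MeOH, 0 °C; then LiOH, THF/H2O, rt; then 2 M HCl; toluene, 110 °C
Reagents that add atoms: none
Why: Chemoselective aldehyde reduction, saponification, then thermal malonic acid decarboxylation with δ-lactonisation; the benzylic centre is not enolisable and is untouched.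

Step 7
Reactants: 12 (4R)-4-[6-(allyloxy)-2,3,4-tris(benzyloxy)phenyl]oxan-2-one
Product: 14 (3S,4S)-4-[6-(allyloxy)-2,3,4-tris(benzyloxy)phenyl]-3-hydroxyoxan-2-one, via potassium enolate 13 (not isolated)
Conditions: KHMDS, THF, −78 °C; then 2-(phenylsulfonyl)-3-phenyloxaziridine, −78 °C; AcOH quench
Reagents that add atoms: 2-(phenylsulfonyl)-3-phenyloxaziridine, O=S(=O)(c1ccccc1)N1OC1c1ccccc1
Why: Davis enolate hydroxylation; the oxidant approaches anti to the adjacent 4-aryl group, giving the 3,4-trans (3S) alcohol, which is also the thermodynamically preferred isomer.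

Step 8
Reactants: 14 (3S,4S)-4-[6-(allyloxy)-2,3,4-tris(benzyloxy)phenyl]-3-hydroxyoxan-2-one
Product: 15 (3S,4S)-4-[6-(allyloxy)-2,3,4-tris(benzyloxy)phenyl]-3-[(tert-butyldimethylsilyl)oxy]oxan-2-one
Conditions: TBSOTf, 2,6-lutidine, CH2Cl2, 0 °C
Reagents that add atoms: tert-butyldimethylsilyl triflate, CC(C)(C)[Si](C)(C)OS(=O)(=O)C(F)(F)F
Why: Silylation masks the secondary alcohol so it cannot form a γ-lactone with the carboxyl groups introduced later.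

Step 9
Reactants: 15 (3S,4S)-4-[6-(allyloxy)-2,3,4-tris(benzyloxy)phenyl]-3-[(tert-butyldimethylsilyl)oxy]oxan-2-one
Product: 17 benzyl (2S,3S)-3-[6-(allyloxy)-2,3,4-tris(benzyloxy)phenyl]-2-[(tert-butyldimethylsilyl)oxy]-5-hydroxypentanoate, via lithium carboxylate 16 (not isolated)
Conditions: LiOH·H2O, THF/H2O, 0 °C to rt; concentrate; then BnBr, DMF, rt (used directly)
Reagents that add atoms: lithium hydroxide, [Li+].[OH-]; benzyl bromide, BrCc1ccccc1
Why: Lactone saponification followed by O-alkylation of the carboxylate frees the primary alcohol and fixes the C3 carboxyl as its benzyl ester.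

Step 10
Reactants: 17 benzyl (2S,3S)-3-[6-(allyloxy)-2,3,4-tris(benzyloxy)phenyl]-2-[(tert-butyldimethylsilyl)oxy]-5-hydroxypentanoate
Product: 19 (3S,4S)-3-[6-(allyloxy)-2,3,4-tris(benzyloxy)phenyl]-5-(benzyloxy)-4-[(tert-butyldimethylsilyl)oxy]-5-oxopentanoic acid, via aldehyde 18 (not isolated)
Conditions: TEMPO (20 mol%), PhI(OAc)2 (2.2 equiv), MeCN/H2O 1:1, rt
Reagents that add atoms: water, O
Why: TEMPO/BAIB oxidation takes the primary alcohol through the aldehyde hydrate to the acid without touching the silyl ether, the ester or the alkene.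

Step 11
Reactants: 19 (3S,4S)-3-[6-(allyloxy)-2,3,4-tris(benzyloxy)phenyl]-5-(benzyloxy)-4-[(tert-butyldimethylsilyl)oxy]-5-oxopentanoic acid
Product: 21 benzyl (2S)-2-[(tert-butyldimethylsilyl)oxy]-2-[(4S)-5,6,7-tris(benzyloxy)-2-oxo-3,4-dihydro-2H-chromen-4-yl]acetate, via phenol acid 20 (not isolated)
Conditions: Pd(PPh3)4 (5 mol%), morpholine, THF, rt; then EDC·HCl, DMAP (cat.), CH2Cl2, rt
Reagents that add atoms: none
Why: Tsuji–Trost deallylation frees the phenol, which lactonises with the only free acid to the six-membered dihydrocoumarin; this rigid ring is the template for the next step.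

Step 12
Reactants: 21 benzyl (2S)-2-[(tert-butyldimethylsilyl)oxy]-2-[(4S)-5,6,7-tris(benzyloxy)-2-oxo-3,4-dihydro-2H-chromen-4-yl]acetate; 22 benzyl bromoacetate
Product: 24 benzyl (2S)-2-[(3S,4S)-5,6,7-tris(benzyloxy)-3-[2-(benzyloxy)-2-oxoethyl]-2-oxo-3,4-dihydro-2H-chromen-4-yl]-2-[(tert-butyldimethylsilyl)oxy]acetate, via lithium enolate 23 (not isolated)
Conditions: LiHMDS, THF/DMPU, −78 °C; then 22, −78 to −45 °C
Reagents that add atoms: none
Why: Enolate alkylation of the more acidic aryl-ester lactone; the electrophile enters anti to the bulky C4 substituent and gives the 3,4-trans (3S) product, which is also the thermodynamic isomer.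

Step 13
Reactants: 24 benzyl (2S)-2-[(3S,4S)-5,6,7-tris(benzyloxy)-3-[2-(benzyloxy)-2-oxoethyl]-2-oxo-3,4-dihydro-2H-chromen-4-yl]-2-[(tert-butyldimethylsilyl)oxy]acetate
Product: 26 tribenzyl (1S,2S,3S)-1-[(tert-butyldimethylsilyl)oxy]-2-[2,3,4-tris(benzyloxy)-6-{[(trifluoromethyl)sulfonyl]oxy}phenyl]butane-1,3,4-tricarboxylate, via phenol triester 25 (not isolated)
Conditions: BnOH (5 equiv), Et3N, DMAP (cat.), CH2Cl2, rt; then PhNTf2, rt
Reagents that add atoms: benzyl alcohol, OCc1ccccc1; N-phenylbis(trifluoromethanesulfonimide), O=S(=O)(N(c1ccccc1)S(=O)(=O)C(F)(F)F)C(F)(F)F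
Why: Transesterification of the activated aryl ester with benzyl alcohol, made irreversible by phenol-selective triflation of the released phenol; no stereocentre is involved.

Step 14
Reactants: 26 tribenzyl (1S,2S,3S)-1-[(tert-butyldimethylsilyl)oxy]-2-[2,3,4-tris(benzyloxy)-6-{[(trifluoromethyl)sulfonyl]oxy}phenyl]butane-1,3,4-tricarboxylate
Product: 27 tribenzyl (1S,2S,3S)-1-hydroxy-2-[2,3,4-tris(benzyloxy)-6-{[(trifluoromethyl)sulfonyl]oxy}phenyl]butane-1,3,4-tricarboxylate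
Conditions: HF·pyridine, THF/pyridine, 0 °C to rt
Reagents that add atoms: none
Why: Buffered, mildly acidic fluoride desilylation frees the alcohol without the alkoxide conditions that would trigger lactonisation onto the benzyl esters.

Step 15
Reactants: 27 tribenzyl (1S,2S,3S)-1-hydroxy-2-[2,3,4-tris(benzyloxy)-6-{[(trifluoromethyl)sulfonyl]oxy}phenyl]butane-1,3,4-tricarboxylate
Product: 28 dibenzyl (2S)-2-[(3S,4S)-5,6,7-tris(benzyloxy)-3-[(benzyloxy)carbonyl]-1-oxo-3,4-dihydro-1H-isochromen-4-yl]butanedioate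
Conditions: Pd(OAc)2 (10 mol%), dppp (10 mol%), CO (1 atm), Et3N, DMF, 70 °C
Reagents that add atoms: carbon monoxide, [C-]#[O+]
Why: Pd-catalysed carbonylative lactonisation (intramolecular alkoxycarbonylation of the aryl triflate); the acyl-palladium is trapped by the secondary alcohol in a six-membered closure with retention at all three stereocentres.

Step 16
Reactants: 28 dibenzyl (2S)-2-[(3S,4S)-5,6,7-tris(benzyloxy)-3-[(benzyloxy)carbonyl]-1-oxo-3,4-dihydro-1H-isochromen-4-yl]butanedioate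
Product: 29 chebulic acid, (2S)-2-[(3S,4S)-3-carboxy-5,6,7-trihydroxy-1-oxo-3,4-dihydro-1H-isochromen-4-yl]butanedioic acid
Conditions: H2 (1 atm), 10% Pd/C, THF, rt
Reagents that add atoms: none
Why: Global hydrogenolysis removes three benzyl ethers and three benzyl esters under neutral conditions; the lactone C–O bond is not benzylic and survives.

**Compound list**
1 | 3,4,5-tris(benzyloxy)benzaldehyde | O=Cc1cc(OCc2ccccc2)c(OCc2ccccc2)c(OCc2ccccc2)c1 | starting material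
2 | 3,4,5-tris(benzyloxy)phenyl formate | O=COc1cc(OCc2ccccc2)c(OCc2ccccc2)c(OCc2ccccc2)c1 | intermediate
3 | 3,4,5-tris(benzyloxy)phenol | Oc1cc(OCc2ccccc2)c(OCc2ccccc2)c(OCc2ccccc2)c1 | intermediate
4 | 2,3,4-tris(benzyloxy)-6-hydroxybenzaldehyde | O=Cc1c(O)cc(OCc2ccccc2)c(OCc2ccccc2)c1OCc1ccccc1 | intermediate
5 | 6-(allyloxy)-2,3,4-tris(benzyloxy)benzaldehyde | O=Cc1c(OCC=C)cc(OCc2ccccc2)c(OCc2ccccc2)c1OCc1ccccc1 | intermediate
6 | (triphenylphosphoranylidene)acetaldehyde | O=CC=P(c1ccccc1)(c1ccccc1)c1ccccc1 | starting material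
7 | (E)-3-[6-(allyloxy)-2,3,4-tris(benzyloxy)phenyl]prop-2-enal | O=C/C=C/c1c(OCC=C)cc(OCc2ccccc2)c(OCc2ccccc2)c1OCc1ccccc1 | intermediate
8 | dimethyl malonate | COC(=O)CC(=O)OC | starting material
9 | dimethyl 2-[(1R)-1-[6-(allyloxy)-2,3,4-tris(benzyloxy)phenyl]-3-oxopropyl]propanedioate | O=CC[C@@H](c1c(OCC=C)cc(OCc2ccccc2)c(OCc2ccccc2)c1OCc1ccccc1)C(C(=O)OC)C(=O)OC | intermediate
10 | dimethyl 2-[(1R)-1-[6-(allyloxy)-2,3,4-tris(benzyloxy)phenyl]-3-hydroxypropyl]propanedioate | OCC[C@@H](c1c(OCC=C)cc(OCc2ccccc2)c(OCc2ccccc2)c1OCc1ccccc1)C(C(=O)OC)C(=O)OC | intermediate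
11 | 2-[(1R)-1-[6-(allyloxy)-2,3,4-tris(benzyloxy)phenyl]-3-hydroxypropyl]propanedioic acid | OCC[C@@H](c1c(OCC=C)cc(OCc2ccccc2)c(OCc2ccccc2)c1OCc1ccccc1)C(C(=O)O)C(=O)O | intermediate
12 | (4R)-4-[6-(allyloxy)-2,3,4-tris(benzyloxy)phenyl]oxan-2-one | O=C1OCC[C@@H](c2c(OCC=C)cc(OCc3ccccc3)c(OCc3ccccc3)c2OCc2ccccc2)C1 | intermediate
13 | potassium enolate of 12 | [K+].[O-]C1=C[C@H](c2c(OCC=C)cc(OCc3ccccc3)c(OCc3ccccc3)c2OCc2ccccc2)CCO1 | intermediate
14 | (3S,4S)-4-[6-(allyloxy)-2,3,4-tris(benzyloxy)phenyl]-3-hydroxyoxan-2-one (3,4-trans) | O=C1OCC[C@@H](c2c(OCC=C)cc(OCc3ccccc3)c(OCc3ccccc3)c2OCc2ccccc2)[C@@H]1O | intermediate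
15 | (3S,4S)-4-[6-(allyloxy)-2,3,4-tris(benzyloxy)phenyl]-3-[(tert-butyldimethylsilyl)oxy]oxan-2-one | O=C1OCC[C@@H](c2c(OCC=C)cc(OCc3ccccc3)c(OCc3ccccc3)c2OCc2ccccc2)[C@@H]1O[Si](C)(C)C(C)(C)C | intermediate
16 | lithium (2S,3S)-3-[6-(allyloxy)-2,3,4-tris(benzyloxy)phenyl]-2-[(tert-butyldimethylsilyl)oxy]-5-hydroxypentanoate | OCC[C@@H](c1c(OCC=C)cc(OCc2ccccc2)c(OCc2ccccc2)c1OCc1ccccc1)[C@H](O[Si](C)(C)C(C)(C)C)C(=O)[O-].[Li+] | intermediate
17 | benzyl (2S,3S)-3-[6-(allyloxy)-2,3,4-tris(benzyloxy)phenyl]-2-[(tert-butyldimethylsilyl)oxy]-5-hydroxypentanoate | OCC[C@@H](c1c(OCC=C)cc(OCc2ccccc2)c(OCc2ccccc2)c1OCc1ccccc1)[C@H](O[Si](C)(C)C(C)(C)C)C(=O)OCc1ccccc1 | intermediate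
18 | benzyl (2S,3S)-3-[6-(allyloxy)-2,3,4-tris(benzyloxy)phenyl]-2-[(tert-butyldimethylsilyl)oxy]-5-oxopentanoate | O=CC[C@@H](c1c(OCC=C)cc(OCc2ccccc2)c(OCc2ccccc2)c1OCc1ccccc1)[C@H](O[Si](C)(C)C(C)(C)C)C(=O)OCc1ccccc1 | intermediate
19 | (3S,4S)-3-[6-(allyloxy)-2,3,4-tris(benzyloxy)phenyl]-5-(benzyloxy)-4-[(tert-butyldimethylsilyl)oxy]-5-oxopentanoic acid | OC(=O)C[C@@H](c1c(OCC=C)cc(OCc2ccccc2)c(OCc2ccccc2)c1OCc1ccccc1)[C@H](O[Si](C)(C)C(C)(C)C)C(=O)OCc1ccccc1 | intermediate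
20 | (3S,4S)-5-(benzyloxy)-4-[(tert-butyldimethylsilyl)oxy]-5-oxo-3-[2,3,4-tris(benzyloxy)-6-hydroxyphenyl]pentanoic acid | OC(=O)C[C@@H](c1c(O)cc(OCc2ccccc2)c(OCc2ccccc2)c1OCc1ccccc1)[C@H](O[Si](C)(C)C(C)(C)C)C(=O)OCc1ccccc1 | intermediate
21 | benzyl (2S)-2-[(tert-butyldimethylsilyl)oxy]-2-[(4S)-5,6,7-tris(benzyloxy)-2-oxo-3,4-dihydro-2H-chromen-4-yl]acetate | O=C1C[C@H]([C@H](O[Si](C)(C)C(C)(C)C)C(=O)OCc2ccccc2)c2c(OCc3ccccc3)c(OCc3ccccc3)c(OCc3ccccc3)cc2O1 | intermediate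
22 | benzyl bromoacetate | BrCC(=O)OCc1ccccc1 | starting material
23 | lithium enolate of 21 | [Li+].[O-]C1=C[C@H]([C@H](O[Si](C)(C)C(C)(C)C)C(=O)OCc2ccccc2)c2c(OCc3ccccc3)c(OCc3ccccc3)c(OCc3ccccc3)cc2O1 | intermediate
24 | benzyl (2S)-2-[(3S,4S)-5,6,7-tris(benzyloxy)-3-[2-(benzyloxy)-2-oxoethyl]-2-oxo-3,4-dihydro-2H-chromen-4-yl]-2-[(tert-butyldimethylsilyl)oxy]acetate (3,4-trans) | O=C1[C@@H](CC(=O)OCc2ccccc2)[C@H]([C@H](O[Si](C)(C)C(C)(C)C)C(=O)OCc2ccccc2)c2c(OCc3ccccc3)c(OCc3ccccc3)c(OCc3ccccc3)cc2O1 | intermediate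
25 | tribenzyl (1S,2S,3S)-1-[(tert-butyldimethylsilyl)oxy]-2-[2,3,4-tris(benzyloxy)-6-hydroxyphenyl]butane-1,3,4-tricarboxylate | O=C(OCc1ccccc1)C[C@H](C(=O)OCc1ccccc1)[C@@H](c1c(O)cc(OCc2ccccc2)c(OCc2ccccc2)c1OCc1ccccc1)[C@H](O[Si](C)(C)C(C)(C)C)C(=O)OCc1ccccc1 | intermediate
26 | tribenzyl (1S,2S,3S)-1-[(tert-butyldimethylsilyl)oxy]-2-[2,3,4-tris(benzyloxy)-6-{[(trifluoromethyl)sulfonyl]oxy}phenyl]butane-1,3,4-tricarboxylate | O=C(OCc1ccccc1)C[C@H](C(=O)OCc1ccccc1)[C@@H](c1c(OS(=O)(=O)C(F)(F)F)cc(OCc2ccccc2)c(OCc2ccccc2)c1OCc1ccccc1)[C@H](O[Si](C)(C)C(C)(C)C)C(=O)OCc1ccccc1 | intermediate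
27 | tribenzyl (1S,2S,3S)-1-hydroxy-2-[2,3,4-tris(benzyloxy)-6-{[(trifluoromethyl)sulfonyl]oxy}phenyl]butane-1,3,4-tricarboxylate | O=C(OCc1ccccc1)C[C@H](C(=O)OCc1ccccc1)[C@@H](c1c(OS(=O)(=O)C(F)(F)F)cc(OCc2ccccc2)c(OCc2ccccc2)c1OCc1ccccc1)[C@H](O)C(=O)OCc1ccccc1 | intermediate
28 | dibenzyl (2S)-2-[(3S,4S)-5,6,7-tris(benzyloxy)-3-[(benzyloxy)carbonyl]-1-oxo-3,4-dihydro-1H-isochromen-4-yl]butanedioate | O=C(OCc1ccccc1)C[C@H](C(=O)OCc1ccccc1)[C@H]1c2c(cc(OCc3ccccc3)c(OCc3ccccc3)c2OCc2ccccc2)C(=O)O[C@@H]1C(=O)OCc1ccccc1 | intermediate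
29 | chebulic acid | O=C(O)C[C@H](C(=O)O)[C@H]1c2c(cc(O)c(O)c2O)C(=O)O[C@@H]1C(=O)O | target

**Totals:** 16 steps; longest linear sequence 16 steps (fully linear).

**Three steps most likely to fail, with fallbacks**

Step 5 (Michael addition to an electron-rich enal whose aryl group carries two ortho oxygens; rate and ee are the concern). The fallback sets out from 4 and uses the free phenol instead of protecting it. Wittig reaction of 4 with 6 gives (E)-3-[2,3,4-tris(benzyloxy)-6-hydroxyphenyl]prop-2-enal F1. With the same catalyst and 8, the ortho-hydroxyl drives a domino Michael addition/hemiacetalisation that traps the adduct as the lactol dimethyl 2-[(4R)-5,6,7-tris(benzyloxy)-2-hydroxy-3,4-dihydro-2H-chromen-4-yl]propanedioate F2. The lactol is in equilibrium with its open phenol-aldehyde form; O-allylation of that phenoxide (allyl bromide, K2CO3, DMF, 0 °C) is much faster than C-alkylation of the hindered substituted malonate and returns to the route at 9.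

Step 12 (the aryl-ester enolate can fragment to a ketene above about −40 °C, and the alkylation may be sluggish). The fallback sets out from 19 and replaces the ring template by an Evans auxiliary. N-Acylation of (S)-4-benzyl-1,3-oxazolidin-2-one with 19 (PivCl, Et3N, then the oxazolidinone and LiCl) gives benzyl (2S,3S)-3-[6-(allyloxy)-2,3,4-tris(benzyloxy)phenyl]-5-[(4S)-4-benzyl-2-oxo-1,3-oxazolidin-3-yl]-2-[(tert-butyldimethylsilyl)oxy]-5-oxopentanoate F3. NaHMDS then 22 at −78 °C alkylates the chelated Z-enolate on the face away from the benzyl group and gives dibenzyl (2S,3S,4S)-3-[6-(allyloxy)-2,3,4-tris(benzyloxy)phenyl]-4-{[(4S)-4-benzyl-2-oxo-1,3-oxazolidin-3-yl]carbonyl}-2-[(tert-butyldimethylsilyl)oxy]hexanedioate F4. LiOH/H2O2 cleaves the auxiliary to 1,4-dibenzyl 3-hydrogen (1S,2S,3S)-2-[6-(allyloxy)-2,3,4-tris(benzyloxy)phenyl]-1-[(tert-butyldimethylsilyl)oxy]butane-1,3,4-tricarboxylate F5. BnBr/K2CO3 gives tribenzyl (1S,2S,3S)-2-[6-(allyloxy)-2,3,4-tris(benzyloxy)phenyl]-1-[(tert-butyldimethylsilyl)oxy]butane-1,3,4-tricarboxylate F6. Pd(PPh3)4/morpholine removes the allyl group and the fallback comes back at 25, which is triflated as in step 13.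

Step 15 (oxidative addition to a hindered, electron-rich aryl triflate; the free alcohol could instead lactonise onto a benzyl ester under base and heat). The fallback sets out from 26 and builds the acyl group while the alcohol is still silylated. Pd(OAc)2/Xantphos-catalysed aryloxycarbonylation with 2,4,6-trichlorophenyl formate and Et3N (toluene, 80 °C) gives the active ester tribenzyl (1S,2S,3S)-1-[(tert-butyldimethylsilyl)oxy]-2-[2,3,4-tris(benzyloxy)-6-[(2,4,6-trichlorophenoxy)carbonyl]phenyl]butane-1,3,4-tricarboxylate F7. HF·pyridine then frees the alcohol to give tribenzyl (1S,2S,3S)-1-hydroxy-2-[2,3,4-tris(benzyloxy)-6-[(2,4,6-trichlorophenoxy)carbonyl]phenyl]butane-1,3,4-tricarboxylate F8. Et3N/DMAP closes the lactone by acyl transfer from the aryl ester, which is far more electrophilic than the benzyl esters, and the fallback comes back at 28.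

**Further compounds**
F1 | step 5 | (E)-3-[2,3,4-tris(benzyloxy)-6-hydroxyphenyl]prop-2-enal | O=C/C=C/c1c(O)cc(OCc2ccccc2)c(OCc2ccccc2)c1OCc1ccccc1
F2 | step 5 | dimethyl 2-[(4R)-5,6,7-tris(benzyloxy)-2-hydroxy-3,4-dihydro-2H-chromen-4-yl]propanedioate | OC1C[C@H](C(C(=O)OC)C(=O)OC)c2c(OCc3ccccc3)c(OCc3ccccc3)c(OCc3ccccc3)cc2O1
F3 | step 12 | benzyl (2S,3S)-3-[6-(allyloxy)-2,3,4-tris(benzyloxy)phenyl]-5-[(4S)-4-benzyl-2-oxo-1,3-oxazolidin-3-yl]-2-[(tert-butyldimethylsilyl)oxy]-5-oxopentanoate | O=C(C[C@@H](c1c(OCC=C)cc(OCc2ccccc2)c(OCc2ccccc2)c1OCc1ccccc1)[C@H](O[Si](C)(C)C(C)(C)C)C(=O)OCc1ccccc1)N1[C@@H](Cc2ccccc2)COC1=O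
F4 | step 12 | dibenzyl (2S,3S,4S)-3-[6-(allyloxy)-2,3,4-tris(benzyloxy)phenyl]-4-{[(4S)-4-benzyl-2-oxo-1,3-oxazolidin-3-yl]carbonyl}-2-[(tert-butyldimethylsilyl)oxy]hexanedioate | O=C([C@@H](CC(=O)OCc1ccccc1)[C@@H](c1c(OCC=C)cc(OCc2ccccc2)c(OCc2ccccc2)c1OCc1ccccc1)[C@H](O[Si](C)(C)C(C)(C)C)C(=O)OCc1ccccc1)N1[C@@H](Cc2ccccc2)COC1=O
F5 | step 12 | 1,4-dibenzyl 3-hydrogen (1S,2S,3S)-2-[6-(allyloxy)-2,3,4-tris(benzyloxy)phenyl]-1-[(tert-butyldimethylsilyl)oxy]butane-1,3,4-tricarboxylate | OC(=O)[C@@H](CC(=O)OCc1ccccc1)[C@@H](c1c(OCC=C)cc(OCc2ccccc2)c(OCc2ccccc2)c1OCc1ccccc1)[C@H](O[Si](C)(C)C(C)(C)C)C(=O)OCc1ccccc1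
F6 | step 12 | tribenzyl (1S,2S,3S)-2-[6-(allyloxy)-2,3,4-tris(benzyloxy)phenyl]-1-[(tert-butyldimethylsilyl)oxy]butane-1,3,4-tricarboxylate | O=C(OCc1ccccc1)C[C@H](C(=O)OCc1ccccc1)[C@@H](c1c(OCC=C)cc(OCc2ccccc2)c(OCc2ccccc2)c1OCc1ccccc1)[C@H](O[Si](C)(C)C(C)(C)C)C(=O)OCc1ccccc1
F7 | step 15 | tribenzyl (1S,2S,3S)-1-[(tert-butyldimethylsilyl)oxy]-2-[2,3,4-tris(benzyloxy)-6-[(2,4,6-trichlorophenoxy)carbonyl]phenyl]butane-1,3,4-tricarboxylate | O=C(OCc1ccccc1)C[C@H](C(=O)OCc1ccccc1)[C@@H](c1c(C(=O)Oc2c(Cl)cc(Cl)cc2Cl)cc(OCc2ccccc2)c(OCc2ccccc2)c1OCc1ccccc1)[C@H](O[Si](C)(C)C(C)(C)C)C(=O)OCc1ccccc1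
F8 | step 15 | tribenzyl (1S,2S,3S)-1-hydroxy-2-[2,3,4-tris(benzyloxy)-6-[(2,4,6-trichlorophenoxy)carbonyl]phenyl]butane-1,3,4-tricarboxylate | O=C(OCc1ccccc1)C[C@H](C(=O)OCc1ccccc1)[C@@H](c1c(C(=O)Oc2c(Cl)cc(Cl)cc2Cl)cc(OCc2ccccc2)c(OCc2ccccc2)c1OCc1ccccc1)[C@H](O)C(=O)OCc1ccccc1
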